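**Plan** (abscisic-acid numbering: ring C1'–C6', C5 = side-chain carbon on C1', C8' = the CH2O carbon on C6')
1. Enabling feature: C5 (on C1') and C8' (on C6') are cis on the six-membered ring, so they can be joined through oxygen as a γ-lactone; its α-keto-enol form, 3-hydroxy-4-methylfuran-2(5H)-one, is nucleophilic at C6' and, once alkylated, electrophilic at C1'.
2. Cuts: C8'O–acyl (HMG ester); C3–C4 (Heck) and C4=C5 (methylenation) of the dienoate; C4'=O (allylic C–H oxidation); C2'=C3' (from a C3' ketol by reduction and elimination); C1'–C2' (aldol) and C5'–C6' (Michael) of the carbocycle.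
3. Forward order: furanone → Michael/aldol annulation with pent-1-en-3-one (the only carbocycle, built on the lactone) → C2'=C3' alkene → lactol → vinyl carbinol (lactone opened, C8'–OH freed) → HMG ester → enone → dienoate → diacid.
4. Stereochemistry: C6' from the chiral bifunctional catalyst in the Michael step; C1' from the obligatory cis ring fusion; HMG C3 from (R)-mevalonolactone; 4E from syn-insertion/syn-β-hydride elimination; 2Z from (Z)-3-iodobut-2-enoic acid (anti addition of HI to but-2-ynoic acid).

Key step: step 2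

Assumption: the sense of induction on this furanone cannot be assigned in advance; quinine- and quinidine-derived squaramides are pseudoenantiomers, and the one that gives the (S) quaternary carbon of 6 is used (written below as the quinidine series).

**Step 1**
Reactants: 1 2-oxobutanoic acid; 2 formaldehyde
Product: 4 3-hydroxy-4-methylfuran-2(5H)-one, via 4-hydroxy-3-methyl-2-oxobutanoic acid 3 (not isolated)
Conditions: K2CO3, 37% aq. CH2O (1.0 equiv), H2O, 0 °C → rt; then conc. HCl, 90 °C
Reagents that add atoms: none
Why: Base-mediated aldol addition of the keto-acid enolate to formaldehyde gives the γ-hydroxy-α-keto acid, which lactonises and enolises on acidification (the established route to 3-hydroxyfuranones); one equivalent of formaldehyde limits double hydroxymethylation.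

**Step 2**
Reactants: 4 3-hydroxy-4-methylfuran-2(5H)-one; 5 pent-1-en-3-one
Product: 7 (3aS,7aR)-7a-hydroxy-3a,7-dimethylhexahydro-2-benzofuran-1,6-dione (cis-fused ketol lactone, C7 = C2' unassigned), via keto lactone Michael adduct 6 (not isolated)
Conditions: 9-amino-9-deoxy-epi-quinidine 3,5-(CF3)2C6H3 squaramide (10 mol %), PhMe, −30 °C; then DBU (10 mol %), 0 °C
Reagents that add atoms: none
Why: The quinuclidine nitrogen of the catalyst deprotonates the acidic enol of 4 and the squaramide N–H bonds hold 5, so the ion-paired enolate adds through C6' to the terminal carbon of the enone (C5'–C6' bond) and unveils the non-enolisable, strongly electrophilic C1' ketone of α-keto lactone 6; DBU then enolises the ethyl ketone and its CH2 (C2') adds to C1' (C1'–C2' bond). The closest known reaction type is the bifunctional tertiary-amine/hydrogen-bond-donor-catalysed conjugate addition of enolised cyclic 1,2-dicarbonyl compounds to vinyl ketones with formation of a quaternary centre, followed by intramolecular aldol addition, that is, a Robinson annulation halted at the ketol. The carbocycle closes in the 6-(enolendo)-exo-trig mode, and the only other enolisable carbon (C4') could give no more than a four-membered ring. C6' is set by the catalyst, which exposes one face of the planar enolate to the bound enone; C1' follows from the template, because a six-membered ring spanning two adjacent atoms of a γ-lactone can only be cis-fused, which places the C1' hydroxyl cis to the C6' methyl and C5 cis to C8'; C2' is left uncontrolled and ceases to be a stereocentre in step 4. The step needs C- over O-alkylation (the O-adduct can revert, the C-adduct cannot) and arrest at the ketol, which low temperature, substoichiometric base and direct reduction in step 3 should secure.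

**Step 3**
Reactants: 7 ketol lactone
Product: 8 (3aS,7aR)-6,7a-dihydroxy-3a,7-dimethylhexahydro-2-benzofuran-1(3H)-one (6-OH cis to 7-CH3)
Conditions: LiBH(s-Bu)3 (2.2 equiv), THF, −78 °C; then H2O
Reagents that add atoms: none
Why: Chemoselective ketone reduction by a hindered trialkylborohydride (lactone untouched at −78 °C); hydride should approach anti to the flanking C2' methyl, so the C3' hydroxyl is cis to that methyl in either C2' epimer, the arrangement needed for anti elimination toward C2'.

**Step 4**
Reactants: 8 diol lactone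
Product: 10 (3aS,7aR)-7a-hydroxy-3a,7-dimethyl-3a,4,5,7a-tetrahydro-2-benzofuran-1(3H)-one, via C3' mesylate 9 (not isolated)
Conditions: MsCl, Et3N, CH2Cl2, −10 °C; then DBU, PhMe, 100 °C
Reagents that add atoms: none
Why: Selective sulfonylation of the secondary alcohol (the tertiary α-hydroxy-lactone OH is too hindered) and E2 elimination from the conformer with axial mesylate and antiperiplanar C2'–H; Zaitsev orientation should favour the trisubstituted C2'=C3' alkene, and the unassigned centres C2' and C3' are both destroyed.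

**Step 5**
Reactants: 10 alkene lactone
Product: 11 (3aS,7aR)-3a,7-dimethyl-1,3,3a,4,5,7a-hexahydro-2-benzofuran-1,7a-diol (lactol, anomers)
Conditions: i-Bu2AlH (2.5 equiv), CH2Cl2, −78 °C; aq. potassium sodium tartrate
Reagents that add atoms: none
Why: Half-reduction of a lactone to the lactol; the tetrahedral aluminium alkoxide is stable at −78 °C, so over-reduction should not occur and the ring stereocentres are untouched.

**Step 6**
Reactants: 11 lactol
Product: 12 (1R,6S)-1-ethenyl-6-(hydroxymethyl)-2,6-dimethylcyclohex-2-en-1-ol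
Conditions: Ph3PCH3Br, KOt-Bu (excess), THF, 0 → 50 °C
Reagents that add atoms: methyltriphenylphosphonium bromide, C[P+](c1ccccc1)(c1ccccc1)c1ccccc1.[Br-]
Why: Wittig methylenation of the ring-opened hydroxy aldehyde; the small, reactive ylide tolerates the hindered α-hydroxy aldehyde, and ring opening frees C8'–OH while C5 becomes the vinyl CH.

**Step 7**
Reactants: 13 (R)-mevalonolactone
Product: 15 benzyl (3R)-3,5-dihydroxy-3-methylpentanoate, via potassium (R)-mevalonate 14 (not isolated)
Conditions: KOH, H2O/MeOH, rt; evaporate; BnBr, DMF, rt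
Reagents that add atoms: potassium hydroxide, [K+].[OH-]; benzyl bromide, BrCc1ccccc1
Why: Saponification opens the δ-lactone and SN2 O-alkylation of the carboxylate masks the original carboxyl temporarily, leaving the primary alcohol free; the quaternary stereocentre is not involved.

**Step 8**
Reactants: 15 benzyl (R)-mevalonate
Product: 16 (3R)-5-(benzyloxy)-3-hydroxy-3-methyl-5-oxopentanoic acid
Conditions: TEMPO (cat.), PhI(OAc)2, MeCN/H2O, rt
Reagents that add atoms: water, O
Why: Nitroxyl-catalysed oxidation takes the primary alcohol through the aldehyde hydrate to the acid and leaves the tertiary alcohol and the benzyl ester untouched.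

**Step 9**
Reactants: 16 benzyl half-ester acid
Product: 17 1-benzyl 5-[2-(trimethylsilyl)ethyl] (3S)-3-hydroxy-3-methylpentanedioate
Conditions: Me3SiCH2CH2OH, EDC·HCl, DMAP (cat.), CH2Cl2, 0 °C → rt
Reagents that add atoms: 2-(trimethylsilyl)ethanol, C[Si](C)(C)CCO
Why: Steglich esterification caps the new carboxyl as a fluoride-labile 2-(trimethylsilyl)ethyl ester, orthogonal to benzyl (the descriptor changes by priority only).

**Step 10**
Reactants: 17 mixed diester
Product: 18 (3S)-3-hydroxy-3-methyl-5-oxo-5-[2-(trimethylsilyl)ethoxy]pentanoic acid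
Conditions: H2 (1 atm), Pd/C, EtOAc, rt
Reagents that add atoms: none
Why: Hydrogenolysis of the benzyl ester frees the carboxyl that was C1 of mevalonolactone, so that acylation through it leads to the (3R) half-ester of the target.

**Step 11**
Reactants: 12 vinyl diol; 18 HMG half-ester acid
Product: 19 {(1S,2R)-2-ethenyl-2-hydroxy-1,3-dimethylcyclohex-3-en-1-yl}methyl 2-(trimethylsilyl)ethyl (3S)-3-hydroxy-3-methylpentanedioate
Conditions: EDC·HCl, DMAP, CH2Cl2, 0 °C → rt
Reagents that add atoms: none
Why: Steglich esterification at the primary C8' hydroxyl, both tertiary alcohols being too hindered to compete; any minor ring enantiomer from step 2 becomes a separable diastereomer here.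

**Step 12**
Reactants: 19 HMG ester
Product: 20 {(1S,2R)-2-ethenyl-2-hydroxy-1,3-dimethyl-5-oxocyclohex-3-en-1-yl}methyl 2-(trimethylsilyl)ethyl (3S)-3-hydroxy-3-methylpentanedioate
Conditions: Rh2(cap)4 (1 mol %; cap = caprolactamate), t-BuOOH (70% aq.), K2CO3, CH2Cl2, rt
Reagents that add atoms: tert-butyl hydroperoxide, CC(C)(C)OO
Why: Dirhodium-caprolactamate/hydroperoxide allylic C–H oxidation of a trisubstituted cyclohexene; C4' is the only allylic methylene (C1' is quaternary, the vinyl group has no allylic hydrogen), and with C8'–O acylated the new enone cannot suffer intramolecular oxa-Michael addition.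

**Step 13**
Reactants: 21 but-2-ynoic acid
Product: 22 (Z)-3-iodobut-2-enoic acid
Conditions: NaI, AcOH, 110 °C
Reagents that add atoms: sodium iodide, [Na+].[I-]
Why: Anti hydroiodination of the ynoic acid (iodide at C3, protonation from the opposite side) gives the Z β-iodo acid that later fixes the 2Z geometry.

**Step 14**
Reactants: 22 (Z)-3-iodobut-2-enoic acid
Product: 23 2-(trimethylsilyl)ethyl (Z)-3-iodobut-2-enoate
Conditions: Me3SiCH2CH2OH, EDC·HCl, DMAP (5 mol %), CH2Cl2, 0 °C
Reagents that add atoms: 2-(trimethylsilyl)ethanol, C[Si](C)(C)CCO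
Why: Carbodiimide esterification at low temperature with little DMAP, to avoid addition–elimination at the β-iodo enoate and loss of the Z geometry.

**Step 15**
Reactants: 20 enone vinyl carbinol; 23 (Z)-iodo enoate
Product: 24 2-(trimethylsilyl)ethyl (2Z,4E)-5-[(1R,6S)-1-hydroxy-6-({[(3S)-3-hydroxy-3-methyl-5-oxo-5-[2-(trimethylsilyl)ethoxy]pentanoyl]oxy}methyl)-2,6-dimethyl-4-oxocyclohex-2-en-1-yl]-3-methylpenta-2,4-dienoate
Conditions: Pd(OAc)2 (10 mol %), Ag2CO3, DMF, 40 °C, dark
Reagents that add atoms: none
Why: Heck reaction under phosphine-free silver-carbonate conditions: zerovalent palladium formed in situ inserts into the C–I bond with retention, syn-carbopalladation at the terminal vinyl carbon and syn β-hydride elimination (only C4–H is available) give the 4E alkene, and silver removes iodide so that palladium hydride should not isomerise the 2Z bond.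

**Step 16**
Reactants: 24 bis(silylethyl) ester
Product: 25 (2Z,4E)-5-[(1R,6S)-6-({[(3R)-4-carboxy-3-hydroxy-3-methylbutanoyl]oxy}methyl)-1-hydroxy-2,6-dimethyl-4-oxocyclohex-2-en-1-yl]-3-methylpenta-2,4-dienoic acid (CNP0183058.1)
Conditions: Bu4NF, THF, 0 °C → rt; aq. HCl to pH 3
Reagents that add atoms: none
Why: Fluoride-induced β-elimination cleaves both 2-(trimethylsilyl)ethyl esters without touching the hindered C8' ester, the enone, the diene geometry or the tertiary alcohols.

**Compound list**
1 | 2-oxobutanoic acid | CCC(=O)C(=O)O | starting material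
2 | formaldehyde | C=O | starting material
3 | 4-hydroxy-3-methyl-2-oxobutanoic acid (racemic, as potassium salt in the flask) | CC(CO)C(=O)C(=O)O | intermediate (not isolated)
4 | 3-hydroxy-4-methylfuran-2(5H)-one | CC1=C(O)C(=O)OC1 | intermediate
5 | pent-1-en-3-one | CCC(=O)C=C | starting material
6 | (4S)-4-methyl-4-(3-oxopentyl)oxolane-2,3-dione | CCC(=O)CC[C@@]1(C)COC(=O)C1=O | intermediate (not isolated)
7 | (3aS,7aR)-7a-hydroxy-3a,7-dimethylhexahydro-2-benzofuran-1,6-dione (C7 unassigned) | CC1C(=O)CC[C@@](C)(COC2=O)[C@]12O | intermediate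
8 | (3aS,7aR)-6,7a-dihydroxy-3a,7-dimethylhexahydro-2-benzofuran-1(3H)-one (6-OH cis to 7-CH3) | CC1C(O)CC[C@@](C)(COC2=O)[C@]12O | intermediate
9 | 6-O-methanesulfonate of 8 | CC1C(OS(C)(=O)=O)CC[C@@](C)(COC2=O)[C@]12O | intermediate (not isolated)
10 | (3aS,7aR)-7a-hydroxy-3a,7-dimethyl-3a,4,5,7a-tetrahydro-2-benzofuran-1(3H)-one | CC1=CCC[C@@](C)(COC2=O)[C@]12O | intermediate
11 | (3aS,7aR)-3a,7-dimethyl-1,3,3a,4,5,7a-hexahydro-2-benzofuran-1,7a-diol (anomers) | CC1=CCC[C@@](C)(COC2O)[C@]12O | intermediate
12 | (1R,6S)-1-ethenyl-6-(hydroxymethyl)-2,6-dimethylcyclohex-2-en-1-ol | CC1=CCC[C@@](C)(CO)[C@@]1(O)C=C | intermediate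
13 | (R)-mevalonolactone | C[C@@]1(O)CCOC(=O)C1 | starting material
14 | potassium (3R)-3,5-dihydroxy-3-methylpentanoate | C[C@@](CC(=O)[O-])(O)CCO.[K+] | intermediate (not isolated)
15 | benzyl (3R)-3,5-dihydroxy-3-methylpentanoate | C[C@@](CC(=O)OCc1ccccc1)(O)CCO | intermediate
16 | (3R)-5-(benzyloxy)-3-hydroxy-3-methyl-5-oxopentanoic acid | C[C@@](CC(=O)OCc1ccccc1)(O)CC(=O)O | intermediate
17 | 1-benzyl 5-[2-(trimethylsilyl)ethyl] (3S)-3-hydroxy-3-methylpentanedioate | C[C@@](CC(=O)OCc1ccccc1)(O)CC(=O)OCC[Si](C)(C)C | intermediate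
18 | (3S)-3-hydroxy-3-methyl-5-oxo-5-[2-(trimethylsilyl)ethoxy]pentanoic acid | C[C@@](CC(=O)O)(O)CC(=O)OCC[Si](C)(C)C | intermediate
19 | {(1S,2R)-2-ethenyl-2-hydroxy-1,3-dimethylcyclohex-3-en-1-yl}methyl 2-(trimethylsilyl)ethyl (3S)-3-hydroxy-3-methylpentanedioate | CC1=CCC[C@@](C)(COC(=O)C[C@](C)(O)CC(=O)OCC[Si](C)(C)C)[C@@]1(O)C=C | intermediate
20 | {(1S,2R)-2-ethenyl-2-hydroxy-1,3-dimethyl-5-oxocyclohex-3-en-1-yl}methyl 2-(trimethylsilyl)ethyl (3S)-3-hydroxy-3-methylpentanedioate | CC1=CC(=O)C[C@@](C)(COC(=O)C[C@](C)(O)CC(=O)OCC[Si](C)(C)C)[C@@]1(O)C=C | intermediate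
21 | but-2-ynoic acid | CC#CC(=O)O | starting material
22 | (Z)-3-iodobut-2-enoic acid | C/C(I)=C/C(=O)O | intermediate
23 | 2-(trimethylsilyl)ethyl (Z)-3-iodobut-2-enoate | C/C(I)=C/C(=O)OCC[Si](C)(C)C | intermediate
24 | bis[2-(trimethylsilyl)ethyl] ester of the target (name in step 15) | CC1=CC(=O)C[C@@](C)(COC(=O)C[C@](C)(O)CC(=O)OCC[Si](C)(C)C)[C@@]1(O)/C=C/C(C)=C\C(=O)OCC[Si](C)(C)C | intermediate
25 | CNP0183058.1 (name in step 16) | CC1=CC(=O)C[C@@](C)(COC(=O)C[C@](C)(O)CC(=O)O)[C@@]1(O)/C=C/C(C)=C\C(=O)O | target

**Count**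
Total steps: 16. Longest linear sequence: 10 steps (1–6, 11, 12, 15, 16); steps 7–10 and 13–14 are side branches.

**Steps most likely to fail**

Step 2. The small, unhindered vinyl ketone may be discriminated poorly by the catalyst, and the base used for ring closure may dehydrate the ketol. Fallback: setting out from 4, condensation with (S)-1-phenylethylamine (PhMe, cat. TsOH, azeotropic removal of water) gives the secondary enamino lactone 4-methyl-3-{[(1S)-1-phenylethyl]amino}furan-2(5H)-one F1. Its aza-ene-type Michael addition to 5 (THF, rt) is the auxiliary-controlled deracemising alkylation known for 1-phenylethylamine imines of α-substituted cyclic ketones, and it gives the imine (4R)-4-methyl-4-(3-oxopentyl)-3-{[(1S)-1-phenylethyl]imino}oxolan-2-one F2, which has the same spatial arrangement at the quaternary carbon as 6. Hydrolysis with aq. AcOH releases 6, which is closed with DBU as before, so the route is rejoined at 7. The antipode of the amine is exchanged if the induction runs the other way.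

Step 4. Proton loss may occur from C4' instead of C2', either through hindered access to C2'–H or because step 3 delivered the other C3' epimer. Fallback: setting out from 9, the elimination is driven to completion without regard to orientation (LiBr, Li2CO3, DMF, 120 °C), which in the unfavourable case gives mainly the C3'=C4' isomer (3aS,7aR)-7a-hydroxy-3a,7-dimethyl-3a,4,7,7a-tetrahydro-2-benzofuran-1(3H)-one F3. Rhodium-hydride double-bond migration (RhCl3·3H2O, EtOH, 80 °C) then moves the alkene to the thermodynamically preferred trisubstituted C2'=C3' position; C1' is quaternary, so migration cannot pass it. The route is rejoined at 10.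

Step 15. Insertion into the hindered vinyl carbinol may be slow, and palladium hydride may scramble the 2Z geometry. Fallback: setting out from 11, Seyferth–Gilbert homologation with the Ohira–Bestmann reagent (K2CO3, MeOH) gives (1R,6S)-1-ethynyl-6-(hydroxymethyl)-2,6-dimethylcyclohex-2-en-1-ol F4. Esterification with 18 as in step 11 gives {(1S,2R)-2-ethynyl-2-hydroxy-1,3-dimethylcyclohex-3-en-1-yl}methyl 2-(trimethylsilyl)ethyl (3S)-3-hydroxy-3-methylpentanedioate F5. Allylic oxidation as in step 12 gives the 5-oxo analogue {(1S,2R)-2-ethynyl-2-hydroxy-1,3-dimethyl-5-oxocyclohex-3-en-1-yl}methyl 2-(trimethylsilyl)ethyl (3S)-3-hydroxy-3-methylpentanedioate F6. Syn hydrostannation (Bu3SnH, PdCl2(PPh3)2 cat., THF, 0 °C) places tin at the terminal carbon and gives {(1S,2R)-2-hydroxy-1,3-dimethyl-5-oxo-2-[(E)-2-(tributylstannyl)ethenyl]cyclohex-3-en-1-yl}methyl 2-(trimethylsilyl)ethyl (3S)-3-hydroxy-3-methylpentanedioate F7. Stille coupling with 23 (Pd(PPh3)4, CuI, CsF, DMF, rt) proceeds with retention at both partners, and the route is rejoined at 24.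

**Further compounds**
F1 | step 2 | 4-methyl-3-{[(1S)-1-phenylethyl]amino}furan-2(5H)-one | CC1=C(N[C@@H](C)c2ccccc2)C(=O)OC1
F2 | step 2 | (4R)-4-methyl-4-(3-oxopentyl)-3-{[(1S)-1-phenylethyl]imino}oxolan-2-one | CCC(=O)CC[C@@]1(C)COC(=O)C1=N[C@@H](C)c2ccccc2
F3 | step 4 | (3aS,7aR)-7a-hydroxy-3a,7-dimethyl-3a,4,7,7a-tetrahydro-2-benzofuran-1(3H)-one | CC1C=CC[C@@](C)(COC2=O)[C@]12O
F4 | step 15 | (1R,6S)-1-ethynyl-6-(hydroxymethyl)-2,6-dimethylcyclohex-2-en-1-ol | CC1=CCC[C@@](C)(CO)[C@@]1(O)C#C
F5 | step 15 | {(1S,2R)-2-ethynyl-2-hydroxy-1,3-dimethylcyclohex-3-en-1-yl}methyl 2-(trimethylsilyl)ethyl (3S)-3-hydroxy-3-methylpentanedioate | CC1=CCC[C@@](C)(COC(=O)C[C@](C)(O)CC(=O)OCC[Si](C)(C)C)[C@@]1(O)C#C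
F6 | step 15 | {(1S,2R)-2-ethynyl-2-hydroxy-1,3-dimethyl-5-oxocyclohex-3-en-1-yl}methyl 2-(trimethylsilyl)ethyl (3S)-3-hydroxy-3-methylpentanedioate | CC1=CC(=O)C[C@@](C)(COC(=O)C[C@](C)(O)CC(=O)OCC[Si](C)(C)C)[C@@]1(O)C#C
F7 | step 15 | {(1S,2R)-2-hydroxy-1,3-dimethyl-5-oxo-2-[(E)-2-(tributylstannyl)ethenyl]cyclohex-3-en-1-yl}methyl 2-(trimethylsilyl)ethyl (3S)-3-hydroxy-3-methylpentanedioate | CC1=CC(=O)C[C@@](C)(COC(=O)C[C@](C)(O)CC(=O)OCC[Si](C)(C)C)[C@@]1(O)/C=C/[Sn](CCCC)(CCCC)CCCC
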